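## Retrosynthetic overview
- The 1,4-dioxane ring is closed last, at C7–O (the oxygen meta to the allyl group), by reductive cycloetherification of a keto-phenol. Hydride adds to the cyclic oxocarbenium ion anti to the C8 methyl group, which gives the cis isomer.
- C7–aryl: the keto-phenol comes from a single addition of 3,4,5-trimethoxyphenylmagnesium bromide to an (S)-3-methyl-1,4-benzodioxin-2-one, in the same flask.
- The lactone comes from O-demethylation and lactonisation of an (S)-2-aryloxypropanoate.
- C8–O (the oxygen para to the allyl group): Mitsunobu inversion of methyl (R)-lactate by eugenol. In eugenol one oxygen is a free OH and the other is OCH3, and this decides which oxygen ends on C8 and which on C7.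
- Ring order: both benzene rings are bought. The temporary lactone ring is formed first and opened by the Grignard reagent. The dioxane ring is formed last.

Assumption: the stereocentres are called C7 (O–CH–aryl) and C8 (O–CH–CH3); the SMILES decodes as (7R,8S), the 2,3-cis benzodioxane, with the C8 oxygen para and the C7 oxygen meta to the allyl group.

## Route

Step 1
Reactants: 1 eugenol (2-methoxy-4-(prop-2-en-1-yl)phenol); 2 methyl (R)-lactate (methyl (2R)-2-hydroxypropanoate)
Product: 3 methyl (2S)-2-[2-methoxy-4-(prop-2-en-1-yl)phenoxy]propanoate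
Conditions: PPh3 (1.2 equiv), DIAD (1.2 equiv), THF, 0 °C to rt
Reagents that add atoms: none
Why: Mitsunobu etherification: the only free OH of 1 (para to the allyl group) displaces the activated lactate hydroxyl by SN2, so C8 is inverted cleanly from R to S and the placement of the two ring oxygens is fixed.

Step 2
Reactants: 3 methyl (2S)-2-[2-methoxy-4-(prop-2-en-1-yl)phenoxy]propanoate
Product: 5 (3S)-3-methyl-7-(prop-2-en-1-yl)-1,4-benzodioxin-2(3H)-one, via phenol ester 4 (not isolated)
Conditions: BBr3 (2.2 equiv), CH2Cl2, −78 to −10 °C; H2O; then p-TsOH·H2O (5 mol %), PhMe, 60 °C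
Reagents that add atoms: none
Why: Lewis-acid aryl methyl ether cleavage followed by lactonisation: bromide attacks the unhindered O-methyl carbon rather than the secondary C8, the freed phenol transesterifies onto the neighbouring ester through a six-membered ring, and no bond at C8 is touched, so it stays S.

Step 3
Reactants: 5 (3S)-3-methyl-7-(prop-2-en-1-yl)-1,4-benzodioxin-2(3H)-one; 6 5-bromo-1,2,3-trimethoxybenzene
Product: 11 (2S,3R)-2-methyl-6-(prop-2-en-1-yl)-3-(3,4,5-trimethoxyphenyl)-2,3-dihydro-1,4-benzodioxine, via (3,4,5-trimethoxyphenyl)magnesium bromide 7 (not isolated), via keto-phenol 8 (not isolated), via cyclic hemiketal 9 (not isolated), via oxocarbenium ion 10 (not isolated)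
Conditions: 6, Mg, THF, 40 °C; add slowly (1.05 equiv) to 5, PhMe, −78 °C; CF3CO2H (1.1 equiv), switch solvent to CH2Cl2; Et3SiH (3 equiv), then CF3CO2H (10 equiv), −30 to 0 °C
Reagents that add atoms: none
Why: Proposed new method: one-flask arylative reductive cycloetherification of an aryl lactone, not yet shown for 1,4-benzodioxin-2-ones or for phenol-derived hemiketals. Reagent 7 adds once to the activated aryl ester of 5 at −78 °C, because the adduct collapses to a magnesium-phenoxide-chelated ketone that is conjugated with the electron-rich aryl ring and branched at C8, and so is the poorer electrophile. Acid frees 8, whose phenol oxygen (meta to allyl) closes onto C7 to give 9, which forms the new C7–O bond. Loss of water gives 10, in which the C8 methyl stands pseudo-axial to avoid allylic 1,2-strain with the coplanar aryl group. Et3SiH, already present when the acid is added, delivers hydride axially on the face anti to that methyl, so H enters trans to CH3, the aryl group ends cis to CH3, C7 becomes R and C8 stays S. At or below 0 °C neither the open aryl ketone nor the monosubstituted allyl alkene is reduced by Et3SiH/CF3CO2H. The closest known reaction type is silane reduction of lactol or hemiketal oxocarbenium ions (C-aryl glycoside synthesis from lactones, reductive etherification of hydroxy ketones).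

## Compound list
1 | eugenol, 2-methoxy-4-(prop-2-en-1-yl)phenol | C=CCc1ccc(O)c(OC)c1 | starting material
2 | methyl (2R)-2-hydroxypropanoate | C[C@@H](O)C(=O)OC | starting material
3 | methyl (2S)-2-[2-methoxy-4-(prop-2-en-1-yl)phenoxy]propanoate | C=CCc1ccc(O[C@@H](C)C(=O)OC)c(OC)c1 | intermediate
4 | methyl (2S)-2-[2-hydroxy-4-(prop-2-en-1-yl)phenoxy]propanoate | C=CCc1ccc(O[C@@H](C)C(=O)OC)c(O)c1 | intermediate
5 | (3S)-3-methyl-7-(prop-2-en-1-yl)-1,4-benzodioxin-2(3H)-one | C=CCc1ccc2c(c1)OC(=O)[C@H](C)O2 | intermediate
6 | 5-bromo-1,2,3-trimethoxybenzene | COc1cc(Br)cc(OC)c1OC | starting material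
7 | (3,4,5-trimethoxyphenyl)magnesium bromide | COc1cc([Mg]Br)cc(OC)c1OC | intermediate
8 | (2S)-2-[2-hydroxy-4-(prop-2-en-1-yl)phenoxy]-1-(3,4,5-trimethoxyphenyl)propan-1-one (formed as its bromomagnesium phenoxide, freed by acid) | C=CCc1ccc(O[C@@H](C)C(=O)c2cc(OC)c(OC)c(OC)c2)c(O)c1 | intermediate
9 | (3S)-3-methyl-7-(prop-2-en-1-yl)-2-(3,4,5-trimethoxyphenyl)-2,3-dihydro-1,4-benzodioxin-2-ol (both C2 epimers) | C=CCc1ccc2c(c1)OC(O)(c1cc(OC)c(OC)c(OC)c1)[C@H](C)O2 | intermediate
10 | (3S)-3-methyl-7-(prop-2-en-1-yl)-2-(3,4,5-trimethoxyphenyl)-3H-1,4-benzodioxin-1-ium (trifluoroacetate counter-ion) | C=CCc1ccc2c(c1)[O+]=C(c1cc(OC)c(OC)c(OC)c1)[C@H](C)O2 | intermediate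
11 | (2S,3R)-2-methyl-6-(prop-2-en-1-yl)-3-(3,4,5-trimethoxyphenyl)-2,3-dihydro-1,4-benzodioxine (cis; 7R,8S) | C=CCc1ccc2c(c1)O[C@H](c1cc(OC)c(OC)c(OC)c1)[C@H](C)O2 | target

## Step count and risks
Total step count: 3. Longest linear sequence: 3 (1 or 2 → 3 → 5 → 11).

**Most likely to fail: step 3 (the proposed new step).**
- Risk: a second addition of 7 to the released ketone, or enolisation of 5.
- Risk: loss of the C8 proton from 10 to give a 1,4-benzodioxine, which would erode the ee.
- Risk: acid ionisation of the benzylic C7–O bond of 11, leading to cis-to-trans drift or over-reduction.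
- Fallback: known chemistry that closes the ring by SN2 instead of oxocarbenium reduction. It sets out from 5 and comes back at 11. Compound 5 is reduced with i-Bu2AlH (PhMe, −78 °C) to the lactol (3S)-3-methyl-7-(prop-2-en-1-yl)-2,3-dihydro-1,4-benzodioxin-2-ol F1. Excess 7 (3 equiv, THF, −78 to 0 °C) then adds to its ring-opened aldehyde under Cram-chelate control, with magnesium held by the phenoxide O, the ether O and the C=O. This gives the threo diol 2-{[(1S,2S)-1-hydroxy-1-(3,4,5-trimethoxyphenyl)propan-2-yl]oxy}-5-(prop-2-en-1-yl)phenol F2, which is separated from any erythro isomer by chromatography. Intramolecular Mitsunobu etherification (PPh3, DIAD, THF, 0 °C) inverts C7 from S to R and gives 11.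

**Second: step 2.**
- Risk: bromide attack at C8, which is activated by the ester, with loss of the lactate unit.
- Risk: HBr addition to the allyl group on quenching.
- Risk: some racemisation of the aryl lactone on handling.
- Fallback: nucleophilic instead of Lewis-acidic dealkylation. It sets out from 3 and comes back at 5. LiOH (THF/H2O, 0 °C) gives (2S)-2-[2-methoxy-4-(prop-2-en-1-yl)phenoxy]propanoic acid F3. NaSEt (DMF, 100 °C) then removes the aryl O-methyl group by SN2 at CH3, while the carboxylate shields C8 from both substitution and deprotonation. This gives (2S)-2-[2-hydroxy-4-(prop-2-en-1-yl)phenoxy]propanoic acid F4. Catalytic p-TsOH in PhMe with a Dean–Stark trap closes it to 5.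

**Third: step 1.**
- Risk: sluggish coupling of the ortho-substituted phenol.
- Risk: difficult removal of the phosphine oxide and hydrazine by-products from the oily ester.
- Fallback: an isolated electrophile and a Williamson alkylation in place of the redox condensation. It sets out from 1 and 2 and comes back at 3. Compound 2 is converted with MsCl/Et3N (CH2Cl2, 0 °C, retention) into methyl (2R)-2-(methanesulfonyloxy)propanoate F5. Compound 1 is then alkylated with it (K2CO3, MeCN, 50 °C) by SN2, with the same R-to-S inversion.

## Further compounds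
F1 | step 3 | (3S)-3-methyl-7-(prop-2-en-1-yl)-2,3-dihydro-1,4-benzodioxin-2-ol | C=CCc1ccc2c(c1)OC(O)[C@H](C)O2
F2 | step 3 | 2-{[(1S,2S)-1-hydroxy-1-(3,4,5-trimethoxyphenyl)propan-2-yl]oxy}-5-(prop-2-en-1-yl)phenol | C=CCc1ccc(O[C@@H](C)[C@@H](O)c2cc(OC)c(OC)c(OC)c2)c(O)c1
F3 | step 2 | (2S)-2-[2-methoxy-4-(prop-2-en-1-yl)phenoxy]propanoic acid | C=CCc1ccc(O[C@@H](C)C(=O)O)c(OC)c1
F4 | step 2 | (2S)-2-[2-hydroxy-4-(prop-2-en-1-yl)phenoxy]propanoic acid | C=CCc1ccc(O[C@@H](C)C(=O)O)c(O)c1
F5 | step 1 | methyl (2R)-2-(methanesulfonyloxy)propanoate | C[C@@H](OS(C)(=O)=O)C(=O)OC
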